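## Structural features

The target (17) is a chromone. Benzene ring A is fused through the C4a–C8a bond to the 4-pyranone ring B, which carries the C4 carbonyl, an unsubstituted C3 and an unbranched pentadecyl chain on C2. Ring A has no free position: hydroxyls sit on C5 and C7, methyls on C6 and C8, and C4a and C8a carry the acyl carbon C4 and the ring oxygen O1. Before ring B is closed the arene is therefore a doubly C-methylated phloroglucinol with mirror symmetry about the C4a···C7 axis. There is no stereocentre and no stereogenic double bond, so no stereochemical relationship has to be set or preserved. The fragile elements are the electron-rich trioxygenated ring once its phenols are free, the base-sensitive pyranone and the chelated C5 hydroxyl; the C15 chain only affects solubility and purification. The real difficulty is regiochemical: a hexasubstituted benzene must be assembled with every substituent placed, and the three-carbon unit C4–C3–C2 must be attached through carbon at C4a. The key step exploits the fact that C4, C3 and C2 form a 1,3-dioxygenated chain on a ring carbon (C4a) whose two neighbours (C5 and C8a) both bear oxygen. This is the pattern of a 3-arylisoxazole made from a 2,6-dialkoxyaryl nitrile oxide, and the same two ortho oxygens stabilise the dipole.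

One point of atom bookkeeping needs correcting. Of the two bonds made in the cycloaddition only C3–C4 remains in 17. The oxygen delivered to C2 fixes the ketone oxidation level there and leaves as water at ring closure. O1 stems from an aryl ether oxygen, and the C4 carbonyl oxygen comes from water.

## Logic of the disconnections

17 is opened at O1–C2, its C4 carbonyl is traced back to a C4–N bond of a vinylogous amide, and the two phenols and the future O1 are traced back to three methyl ethers. This leads through 16 and 15 to 14. The cut removes the heterocycle and leaves an open chain on a symmetric arene, so ring closure can give only one product. The forward step must cleave three aryl methyl ethers (one lying between two methyls), hydrolyse the enamine and dehydrate. The molecule holds no other sensitive function, so strong Lewis and Brønsted acids are tolerable.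

The N–H and C=O pair of 14 is reconnected to the N–O bond of 13. This exchanges a hydrolytically labile 1,3-dicarbonyl equivalent for a robust aromatic ring that survives purification and storage. The forward step must break the N–O bond and nothing else.

13 is cut at C3–C4 and at the bond between C2 and the ring oxygen (target numbering), a retro-(3+2) cycloaddition to 10 and 12. This is the convergent cut: every ring A substituent goes into 10 and the whole chain into 12, and neither fragment holds a stereocentre. The forward step needs a dipole that survives long enough to meet an unactivated alkyne and that adds with its carbon to the terminal alkyne carbon.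

10 is traced back by addition of two hydrogens (through 9) to 8, and by cleavage of C=N to 7. No skeletal bond is cut. The gain is that the dipole is prepared from a stable, purifiable aldehyde. The oxidation must not touch the ring or its methyls, which the absence of any free ring position guarantees.

7 is cut at the C4a–C4 bond (aryl–CHO), leading through 6 and 5 to 4. The one remaining ring hydrogen of 4 lies between two methoxy groups, so the bond can be made by deprotonation and formylation with no regiochemical choice. The methyl ethers serve as directing groups here, as dipole shields later and as phenol protection throughout. The forward step must metalate a crowded position without attacking the benzylic methyls.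

4 is cut at one aryl–CH3 bond (future C6–CH3 or C8–CH3), leading through 3 to 1 and 2. The two free positions of 1 are equivalent and each is flanked by two methoxy groups, so a single product is expected. The demand is clean monometalation and methylation.

12 is cut at the bond between the alkyne carbon (future C2) and the first chain carbon, giving 11 and a two-carbon acetylide nucleophile. The demand is substitution of a primary bromide without elimination.

## Other disconnections considered

Alternative 1: The cut is the C4a–C8a bond, so ring A is made and not bought. The forward key step would treat the 2-pyranone 6-(2,4-dioxononadecyl)-4-hydroxy-3,5-dimethyl-2H-pyran-2-one A2 with Mg(OMe)2. Methoxide should open the lactone to the magnesium chelate of methyl 2,4-dimethyl-3,5,7,9-tetraoxotetracosanoate A3. The C4a methylene of A3 would be acylated by the ester carbon C8a (Claisen condensation) and the ring would aromatise to 1-(2,4,6-trihydroxy-3,5-dimethylphenyl)octadecane-1,3-dione A1. Acid would then close ring B.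
- In favour: it follows the presumed biogenesis and needs no protecting group. A1 is the same compound as intermediate 16 of the chosen route, so the endgame is one mild cyclodehydration without BBr3. On protecting-group economy and on mildness of the last step this alternative is the better plan.
- Against: A2 is not a catalogue compound. Its β,δ-diketone side chain with a C15 tail would have to be attached by polyanion acylation of a methylated hydroxypyranone, through several steps with enolised, poorly crystalline intermediates. Mechanistically A3 can cyclise in several ways (aldol closure of C3 onto the C7 carbonyl, of C8 onto the C4 carbonyl, or relactonisation to A2), and the Claisen mode relies entirely on magnesium chelation.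
- Comparison: the chosen plan never has to form ring A, so that regiochemical question does not arise, but it pays with three methyl ethers to remove. The step counts should be about equal (roughly four to six steps to A2, then two). The risk of alternative 1 lies in preparing its precursor and in the folding mode; that of the chosen plan lies in its last deprotection.

Alternative 2: Three bonds of ring B are cut at once: O1–C8a, C4–C4a and O1–C2. In the forward step CsF would release the aryne from 5-methoxy-4,6-dimethyl-2-(trimethylsilyl)-1,3-phenylene bis(trifluoromethanesulfonate) A5. Cesium octadec-2-ynoate A6 would add through oxygen at C8a, and the carbanion at C4a would attack the ester carbonyl (acyl transfer, overall insertion into the C–O bond). The resulting phenoxide would add 6-endo-dig to the ynone to give 7-methoxy-6,8-dimethyl-2-pentadecyl-5-(trifluoromethanesulfonyloxy)chromone A4. Triflate cleavage and O-demethylation would follow.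
- In favour: it is the most convergent key step of the four. It makes three bonds and ring B itself in one operation, against one lasting bond and a sacrificial ring in the chosen key step, so on bond economy it is the better. A5 is mirror-symmetric, so either triflate may leave. The remaining triflate steers the nucleophile to C8a (the aryne carbon remote from the inductively withdrawing group) and ends as the C5 oxygen.
- Against: A5 is a hexasubstituted benzene needing its own multistep synthesis (a mono-O-methylated dimethylphloroglucinol, ortho-silylation, double triflation), hardly shorter than the way to 10. Attack must occur at an aryne carbon flanked by the C8 methyl. The C4a carbanion lies ortho to a triflate, where loss of triflate to a second aryne or triflyl migration to carbon can compete with the acyl shift. A carboxylate is a weak aryne nucleophile, and the alkyne of A6 can itself react with arynes.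
- Comparison: two deprotections remain after the key step, the same number as in the chosen plan, so the endgames are equal. Alternative 2 is less predictable because four consecutive events must all succeed in one flask, whereas the chosen plan spreads them over separate, well-understood steps. Its total step count is estimated to be two or three higher.

Alternative 3: The cut removes the two ring methyls, C6–CH3 and C8–CH3. The forward key step would couple 6,8-diiodo-5,7-dimethoxy-2-pentadecylchromone A8 twice with (MeBO)3 under Pd(OAc)2/SPhos catalysis with K3PO4 (twofold Suzuki–Miyaura methylation). This would give 5,7-dimethoxy-6,8-dimethyl-2-pentadecylchromone A7, and BBr3 would then give 17. A8 would come from 5,7-dimethoxy-2-pentadecylchromone A9 by double iodination, and A9 from a commercial acetophenone by Baker–Venkataraman chemistry.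
- In favour: ring A oxygenation is bought and the chromone is assembled by classical chemistry. The line is about five to six steps, fewer than the eight of the chosen plan, so on step economy it is the better. No energetic dipole has to be handled.
- Against: iodination must find C6 and C8 and spare the nucleophilic C3 of the pyranone, and nothing in the structure enforces this. Each C–I bond has two ortho substituents (C6 between two methoxy groups, C8 between a methoxy group and the ring oxygen), so coupling with a small alkylboron partner should be slow and protodeiodination should compete. The resulting mono-methyl and unmethylated chromones would differ from A7 by one carbon in a molecule dominated by a C15 chain, a late separation problem.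
- Comparison: the chosen plan places both methyls by directed lithiation on a simple arene, where acidity forces the regiochemistry and by-products are easily removed. The final demethylation is common to both plans (equal). Alternative 3 wins on step count and loses on the reliability of its two selectivity-dependent steps.

Key step: step 6

Remark: 2,4,6-trimethoxytoluene (1) is taken as a catalogue compound; the E oxime and the Z enaminoketone are written as the expected isomers, and neither geometry affects the outcome.

## Steps

Step 1
Reactants: 1 2,4,6-trimethoxytoluene (1,3,5-trimethoxy-2-methylbenzene); 2 iodomethane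
Product: 4 1,3,5-trimethoxy-2,4-dimethylbenzene, via aryllithium 3 (not isolated)
Conditions: n-BuLi, TMEDA, THF, 0 °C to rt; then MeI, −78 °C to rt
Reagents that add atoms: iodomethane, CI
Why: Directed ortho-metalation: a ring hydrogen of 1 lying between two methoxy groups is the most acidic and best-coordinated site, so 3 should form cleanly and be methylated by SN2 attack on 2. The two free ring positions of 1 are equivalent, so only one product is possible.

Step 2
Reactants: 4 1,3,5-trimethoxy-2,4-dimethylbenzene
Product: 7 2,4,6-trimethoxy-3,5-dimethylbenzaldehyde, via aryllithium 5 (not isolated), via lithium aminoalkoxide 6 (not isolated)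
Conditions: n-BuLi, TMEDA, THF, 0 °C to rt; then DMF, −78 °C to rt; aq. HCl work-up
Reagents that add atoms: N,N-dimethylformamide, CN(C)C=O
Why: The single remaining ring hydrogen of 4 is again flanked by two methoxy groups, so the same directed ortho-metalation should give 5. Addition to DMF gives the tetrahedral adduct 6, which cannot react further and releases 7 on acidic work-up (Bouveault-type formylation).

Step 3
Reactants: 7 2,4,6-trimethoxy-3,5-dimethylbenzaldehyde
Product: 8 (E)-2,4,6-trimethoxy-3,5-dimethylbenzaldehyde oxime
Conditions: NH2OH·HCl, NaOAc, EtOH/H2O, reflux
Reagents that add atoms: hydroxylamine hydrochloride, NO.Cl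
Why: Oxime formation by condensation of an aromatic aldehyde with hydroxylamine under acetate buffering; heating compensates for the two ortho substituents. The E isomer is expected, but either geometry serves in step 4.

Step 4
Reactants: 8 (E)-2,4,6-trimethoxy-3,5-dimethylbenzaldehyde oxime
Product: 10 2,4,6-trimethoxy-3,5-dimethylbenzonitrile oxide, via hydroximoyl chloride 9 (not isolated)
Conditions: aq. NaOCl, CH2Cl2, 0 °C; concentrate cold, crystallise, store at −20 °C
Reagents that add atoms: none
Why: Hypochlorite chlorinates the aldoxime carbon to 9 and the basic aqueous phase removes HCl to give the nitrile oxide (dehydrogenation of an aldoxime through a hydroximoyl chloride). The fully substituted ring offers no position for electrophilic chlorination, and the two ortho methoxy groups block dimerisation to the furoxan, so 10 should be isolable as a solid.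

Step 5
Reactants: 11 1-bromopentadecane
Product: 12 1-heptadecyne
Conditions: LiC≡CH·H2NCH2CH2NH2, DMSO, 15 °C to rt
Reagents that add atoms: lithium acetylide–ethylenediamine complex, [Li+].[C-]#C.NCCN
Why: SN2 alkylation of an unbranched primary bromide by lithium acetylide in a dipolar aprotic solvent. The ethylenediamine complex is a weighable acetylide source, and elimination should be minor for this substrate.

Step 6
Reactants: 10 2,4,6-trimethoxy-3,5-dimethylbenzonitrile oxide; 12 1-heptadecyne
Product: 13 5-pentadecyl-3-(2,4,6-trimethoxy-3,5-dimethylphenyl)isoxazole
Conditions: 12 (1.5 equiv), toluene, 80 °C, N2
Reagents that add atoms: none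
Why: The step is a concerted, asynchronous (3+2) dipolar cycloaddition (Huisgen type) of the nitrile oxide across the C≡C bond; its closest known counterpart is the thermal addition of isolable 2,6-disubstituted aryl nitrile oxides to terminal alkynes to give 3-aryl-5-alkylisoxazoles. The dipole carbon (future C4) bonds to the terminal CH of 12 (future C3) and the oxide oxygen to the internal carbon (future C2), so the isoxazole ring is closed in one suprafacial cycloaddition event, not by a stepwise cyclisation, and is aromatic as formed. No stereocentre is created, so no stereocontrol element is required. The selectivity needed is regiochemical (3,5- against 3,4-disubstitution), and two factors act together: the crowded dipole carbon avoids the substituted alkyne carbon, and the larger alkyne HOMO coefficient lies on the terminal carbon. Dimerisation to a furoxan is suppressed by the two ortho methoxy groups, which is why a simple unactivated alkyne can be used without slow-addition technique. The temperature is held at 80 °C to stay below the range in which aryl nitrile oxides isomerise to isocyanates, and the excess of 12 is recovered on chromatography. Of the two bonds formed, C3–C4 stays in the target, while the C2–O bond only fixes the ketone oxidation level at C2.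

Step 7
Reactants: 13 5-pentadecyl-3-(2,4,6-trimethoxy-3,5-dimethylphenyl)isoxazole
Product: 14 (Z)-1-amino-1-(2,4,6-trimethoxy-3,5-dimethylphenyl)octadec-1-en-3-one
Conditions: Mo(CO)6, MeCN/H2O, reflux
Reagents that add atoms: none
Why: Reductive ring opening of an isoxazole: Mo(CO)6 (zerovalent molybdenum) coordinates the ring nitrogen and inserts into the weak N–O bond, and water supplies the protons, giving the Z β-enaminoketone held by an N–H···O hydrogen bond. Aryl methyl ethers, the enaminone C=C and the alkyl chain are inert to this reagent.

Step 8
Reactants: 14 (Z)-1-amino-1-(2,4,6-trimethoxy-3,5-dimethylphenyl)octadec-1-en-3-one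
Product: 17 5,7-dihydroxy-6,8-dimethyl-2-pentadecyl-4H-chromen-4-one (the target), via triol enaminoketone 15 (not isolated), via diketone 16 (not isolated)
Conditions: BBr3 (excess), CH2Cl2, −78 °C to rt; H2O quench; then 6 M aq. HCl, EtOH, 70 °C, N2
Reagents that add atoms: water, O
Why: BBr3 cleaves all three aryl methyl ethers by O-complexation and bromide attack on methyl (the twisted methoxy between two methyls is the most basic and should cleave readily), giving 15 after the quench. Hot aqueous acid hydrolyses the vinylogous amide to 16, whose ortho hydroxyl adds to the C2 ketone and loses water to form the 4-pyranone (cyclodehydration of an ortho-hydroxyaryl 1,3-diketone). The two ortho hydroxyls are equivalent, so one chromone results, and hydrolysis and ring closure may occur in either order without changing the product.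

## Compound list

1 | 2,4,6-trimethoxytoluene (1,3,5-trimethoxy-2-methylbenzene) | Cc1c(OC)cc(OC)cc1OC | starting material
2 | iodomethane | CI | starting material
3 | (2,4,6-trimethoxy-3-methylphenyl)lithium | [Li]c1c(OC)cc(OC)c(C)c1OC | intermediate (not isolated)
4 | 1,3,5-trimethoxy-2,4-dimethylbenzene | Cc1c(OC)cc(OC)c(C)c1OC | intermediate
5 | (2,4,6-trimethoxy-3,5-dimethylphenyl)lithium | [Li]c1c(OC)c(C)c(OC)c(C)c1OC | intermediate (not isolated)
6 | lithium (dimethylamino)(2,4,6-trimethoxy-3,5-dimethylphenyl)methanolate (racemic) | [Li+].[O-]C(N(C)C)c1c(OC)c(C)c(OC)c(C)c1OC | intermediate (not isolated)
7 | 2,4,6-trimethoxy-3,5-dimethylbenzaldehyde | COc1c(C)c(OC)c(C=O)c(OC)c1C | intermediate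
8 | (E)-2,4,6-trimethoxy-3,5-dimethylbenzaldehyde oxime | COc1c(C)c(OC)c(/C=N/O)c(OC)c1C | intermediate
9 | (Z)-N-hydroxy-2,4,6-trimethoxy-3,5-dimethylbenzimidoyl chloride | COc1c(C)c(OC)c(/C(Cl)=N/O)c(OC)c1C | intermediate (not isolated)
10 | 2,4,6-trimethoxy-3,5-dimethylbenzonitrile oxide | COc1c(C)c(OC)c(C#[N+][O-])c(OC)c1C | intermediate
11 | 1-bromopentadecane | CCCCCCCCCCCCCCCBr | starting material
12 | 1-heptadecyne | CCCCCCCCCCCCCCCC#C | intermediate
13 | 5-pentadecyl-3-(2,4,6-trimethoxy-3,5-dimethylphenyl)isoxazole | CCCCCCCCCCCCCCCc1cc(-c2c(OC)c(C)c(OC)c(C)c2OC)no1 | intermediate
14 | (Z)-1-amino-1-(2,4,6-trimethoxy-3,5-dimethylphenyl)octadec-1-en-3-one | CCCCCCCCCCCCCCCC(=O)/C=C(\N)c1c(OC)c(C)c(OC)c(C)c1OC | intermediate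
15 | (Z)-1-amino-1-(2,4,6-trihydroxy-3,5-dimethylphenyl)octadec-1-en-3-one | CCCCCCCCCCCCCCCC(=O)/C=C(\N)c1c(O)c(C)c(O)c(C)c1O | intermediate (not isolated)
16 | 1-(2,4,6-trihydroxy-3,5-dimethylphenyl)octadecane-1,3-dione | CCCCCCCCCCCCCCCC(=O)CC(=O)c1c(O)c(C)c(O)c(C)c1O | intermediate (not isolated)
17 | 5,7-dihydroxy-6,8-dimethyl-2-pentadecyl-4H-chromen-4-one | CCCCCCCCCCCCCCCc1cc(=O)c2c(O)c(C)c(O)c(C)c2o1 | target

## Step count and least certain steps

Total steps: 8. Longest linear sequence: 7 (steps 1, 2, 3, 4, 6, 7, 8); the alkyne branch contributes step 5.

**Step 6 (key step).** The addition to an unactivated alkyne is slow, so at the temperature needed the dipole may be lost through thermal isomerisation to the isocyanate or slow dimerisation before 12 captures it. Some material may also be lost through attack in the 3,4-sense. The fallback forms the same C3–C4 bond by carbonyl addition instead of cycloaddition and sets out from 12 and 7. Deprotonation of 12 with n-BuLi gives (heptadec-1-yn-1-yl)lithium F1, which adds to 7 to give racemic 1-(2,4,6-trimethoxy-3,5-dimethylphenyl)octadec-2-yn-1-ol F2. Oxidation with MnO2 gives 1-(2,4,6-trimethoxy-3,5-dimethylphenyl)octadec-2-yn-1-one F3. BBr3 then removes the methyl groups to give 1-(2,4,6-trihydroxy-3,5-dimethylphenyl)octadec-2-yn-1-one F4, whose ortho hydroxyl closes onto the ynone in the 6-endo mode (Et2NH, EtOH). The route is rejoined at 17.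

**Step 8.** The enaminoketone can hold boron as an N,O-chelate that resists hydrolysis, so unmasking may stall. Prolonged heating in strong acid may instead cause protodeacylation of the electron-rich aryl ketone. The fallback reverses the order of events and sets out from 13. BBr3 acts on the inert isoxazole ring system to give 2,4-dimethyl-6-(5-pentadecylisoxazol-3-yl)benzene-1,3,5-triol F5. N–O cleavage (Mo(CO)6 in wet MeCN, or H2 over Raney Ni) then gives 15 directly. The route is rejoined at 15, which closes to 17 under mild aqueous acid.

**Step 2.** Metalation of the last, crowded ring position may be incomplete, and lateral lithiation of a methyl group flanked by two methoxy groups may compete, leading to mixtures after the DMF quench. The fallback replaces deprotonation by halogen–metal exchange and sets out from 4. Electrophilic bromination (NBS, MeCN) at the only free, strongly activated ring position gives 1-bromo-2,4,6-trimethoxy-3,5-dimethylbenzene F6. Bromine–lithium exchange with n-BuLi at −78 °C then gives 5 regiospecifically. The route is rejoined at 5 and continues with DMF as in step 2.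

**Step 4.** The free dipole may be lost during isolation through hydration, dimerisation on concentration or isomerisation on warming, and oxidation of the hindered oxime may be incomplete. The fallback never accumulates the dipole and sets out from 8. Chlorination with NCS in DMF gives 9, which is isolated. Slow addition of Et3N to 9 in the presence of excess 12 releases 10 at low stationary concentration, where it is trapped. The route is rejoined at 13; no compound outside the compound list is made (F0).

## Further compounds

F1 | step 6 | (heptadec-1-yn-1-yl)lithium | [Li]C#CCCCCCCCCCCCCCCC
F2 | step 6 | 1-(2,4,6-trimethoxy-3,5-dimethylphenyl)octadec-2-yn-1-ol (racemic) | CCCCCCCCCCCCCCCC#CC(O)c1c(OC)c(C)c(OC)c(C)c1OC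
F3 | step 6 | 1-(2,4,6-trimethoxy-3,5-dimethylphenyl)octadec-2-yn-1-one | CCCCCCCCCCCCCCCC#CC(=O)c1c(OC)c(C)c(OC)c(C)c1OC
F4 | step 6 | 1-(2,4,6-trihydroxy-3,5-dimethylphenyl)octadec-2-yn-1-one | CCCCCCCCCCCCCCCC#CC(=O)c1c(O)c(C)c(O)c(C)c1O
F5 | step 8 | 2,4-dimethyl-6-(5-pentadecylisoxazol-3-yl)benzene-1,3,5-triol | CCCCCCCCCCCCCCCc1cc(-c2c(O)c(C)c(O)c(C)c2O)no1
F6 | step 2 | 1-bromo-2,4,6-trimethoxy-3,5-dimethylbenzene | COc1c(C)c(OC)c(Br)c(OC)c1C
F0 | step 4 | none | none
A1 | alternative 1 | 1-(2,4,6-trihydroxy-3,5-dimethylphenyl)octadecane-1,3-dione | CCCCCCCCCCCCCCCC(=O)CC(=O)c1c(O)c(C)c(O)c(C)c1O
A2 | alternative 1 | 6-(2,4-dioxononadecyl)-4-hydroxy-3,5-dimethyl-2H-pyran-2-one | CCCCCCCCCCCCCCCC(=O)CC(=O)Cc1oc(=O)c(C)c(O)c1C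
A3 | alternative 1 | methyl 2,4-dimethyl-3,5,7,9-tetraoxotetracosanoate (mixture of stereoisomers and enol forms) | CCCCCCCCCCCCCCCC(=O)CC(=O)CC(=O)C(C)C(=O)C(C)C(=O)OC
A4 | alternative 2 | 7-methoxy-6,8-dimethyl-2-pentadecyl-5-(trifluoromethanesulfonyloxy)chromone | CCCCCCCCCCCCCCCc1cc(=O)c2c(OS(=O)(=O)C(F)(F)F)c(C)c(OC)c(C)c2o1
A5 | alternative 2 | 5-methoxy-4,6-dimethyl-2-(trimethylsilyl)-1,3-phenylene bis(trifluoromethanesulfonate) | COc1c(C)c(OS(=O)(=O)C(F)(F)F)c([Si](C)(C)C)c(OS(=O)(=O)C(F)(F)F)c1C
A6 | alternative 2 | cesium octadec-2-ynoate | CCCCCCCCCCCCCCCC#CC(=O)[O-].[Cs+]
A7 | alternative 3 | 5,7-dimethoxy-6,8-dimethyl-2-pentadecylchromone | CCCCCCCCCCCCCCCc1cc(=O)c2c(OC)c(C)c(OC)c(C)c2o1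
A8 | alternative 3 | 6,8-diiodo-5,7-dimethoxy-2-pentadecylchromone | CCCCCCCCCCCCCCCc1cc(=O)c2c(OC)c(I)c(OC)c(I)c2o1
A9 | alternative 3 | 5,7-dimethoxy-2-pentadecylchromone | CCCCCCCCCCCCCCCc1cc(=O)c2c(OC)cc(OC)cc2o1
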